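Percent of the substrate charged is the unit of the questions below, so the partner's budget should be told in it too.

| setting | delta | theta | flask |
|---|---|---|---|
| substrate | 0.050 M | 0.050 M | 0.050 M |
| coupling partner | 0.055 M | 0.11 M | 0.0550 M |
| remark | the very flask that is asked about, followed so far | run made earlier |  |
| time |  |  | 2.5 h |

- delta (time / min: double product / %): 20.0: 18.8; 25.0: 22.4; 40.0: 28.7; 60.0: 33.9
- theta (time / h: double product / %): 0.333: 43.2; 0.667: 58.9; 1.33: 64.9; 2.50: 55.8

(each reading ± 0.5 percentage points)

- what was read earlier has a scatter of 0.5 percentage points, one standard deviation
- a reading or a percentage of double product counts all its forms, free or not

* the moment within 2.5 h at which there is most double product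
* the amount of double product, in percent of the substrate charged, at that time
* the first time at which double product reaches 9.9 %, in the same percent

How much double product can the asked flask hold? I read the name as two couplings, so each double product costs two coupling partners. That makes 55.0 %; call this, half of c(coupling partner) over c(substrate) at the start, the partner ceiling.

Which charge stops it? The coupling partner is the limiting reagent for double product in the asked flask, because its ceiling lies lower than the 100 % the substrate allows. The delta run, this same flask followed so far, stands lower than that ceiling at 33.9 %.

But is a ceiling ever reached? Not in the theta run. Its partner would allow 110 %, so there the substrate caps it. Its highest reading is 64.9 %, and the last is 9.1 percentage points lower, far more than the scatter. Double product is being lost there. So the theta run reads a share of 0.649 of its ceiling.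

Does that share carry over? Roughly, and this is the weak spot, since it comes from one run with four readings. Still, I commit to 35.7 % for the asked flask.

The forecast says 35.5 % at 1.4 h for the peak, on the ground that the partner “is almost exhausted by about 1 h, so formation stalls”. Its 0.19 h for the first question rests on a separate estimate from the early course of the flask. My reckoning gives no times, so those are the forecast's own.

The asked flask peaks at 33.0 % at 1.20 h and first reaches 9.9 % at 0.184 h, so the forecast's peak time was 1.17 times too late.

    substrate + coupling partner → single product + by-product (k = 37.0 L mol⁻¹ h⁻¹)
    coupling partner + single product → double product + by-product (k = 120 L mol⁻¹ h⁻¹)
    double product → over-reaction product (k = 0.320 h⁻¹)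
    coupling partner + double product ⇌ idle adduct, settled at all times (K = 10.0 L mol⁻¹)

At that peak, 7.96 % of the substrate charged stands as over-reaction product. The peak is 0.600 of the partner ceiling, lower than the theta share, which puts my reckoning 2.7 points high.

With 0.093 M of coupling partner in the neighbour flask, the ceiling is 93.0 %, and the theta share gives 60.4 %. The computed best there is 56.9 %.

(The data were computed from invented constants, noise included.)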